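## Plan

- **Cuts:** the C8 ester and the side-chain C–Cl bond, the C13 acetate, then the C5=C6 bond (ring closure), the C1–O ketal bond, the C2–C3 bond (alkyne + epoxide), the C8–C9 bond (allylation); the butenolide is traced back to a 2-silylfuran.
- **Forward order of rings:** the furan (latent butenolide) is there from the start; a temporary γ-lactone sets C8 and C10 and is opened to an alkyne; after union with the epoxide the butenolide is unmasked, then the oxolane (C1–C4, O) is formed as its methyl ketal; the nine-membered ring (C4–C5–C6–C7–C8–C9–C10–C1–O) is closed last; acylations and HCl finish.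
- **Enabling feature:** C6 is the γ-carbon of the 7(11)-en-6,12-olide ring, so it is a latent aromatic 2-oxidofuran nucleophile. C5 is a non-enolisable aldehyde carbon on quaternary C4 of the oxolane ring, whose 1,4-oxygen bridge holds the C5 and C10 arms cis.
- **Stereochemistry:** C8 from a catalytic asymmetric allylation; C10 from hydrogenation of the α-methylene lactone anti to the C8 substituent; C4 from (S)-2-methylglycidol; C1 is dictated by C4 through the bridge; C2′ from methyl (S)-2-methylglycidate; the 5E geometry is imposed by the ring.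

Key step: step 16

Assumption: the bridged hemiketal is taken to be the stable closed form of the C1 ketone/C4 alcohol pair, so aqueous acid delivers C1 in the configuration fixed by C4.

Notation: positions follow germacranolide numbering (C1 hemiketal carbon, C4 methyl-bearing ether carbon, C5=C6 exocyclic alkene, C7/C11/C12 butenolide, C8 ester carbinol, C10 CH(CH3), C13 acetoxymethyl carbon). FurSi = 5-(tert-butyldimethylsilyl)-4-{[(tert-butyldimethylsilyl)oxy]methyl}furan-3-yl; TBS = tert-butyldimethylsilyl; PMB = 4-methoxybenzyl.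

## Route

Step 1
Reactants: 1 furan-3-ylmethanol
Product: 2 tert-butyl(furan-3-ylmethoxy)dimethylsilane
Conditions: TBSCl, imidazole, DMF, 0 °C to rt
Reagents that add atoms: tert-butyldimethylsilyl chloride, CC(C)(C)[Si](C)(C)Cl
Why: Standard silylation of a primary alcohol; the O-silyl group is the silicon source for the next step.

Step 2
Reactants: 2 tert-butyl(furan-3-ylmethoxy)dimethylsilane
Product: 3 [2-(tert-butyldimethylsilyl)furan-3-yl]methanol
Conditions: n-BuLi (1.2 equiv), HMPA, THF, −78 °C to rt; H2O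
Reagents that add atoms: none
Why: Ether-directed lithiation at furan C2 followed by 1,4 O-to-C silyl migration (retro-Brook rearrangement) puts silicon on the carbon that becomes the lactone carbonyl C12 and frees the alkoxide.

Step 3
Reactants: 3 [2-(tert-butyldimethylsilyl)furan-3-yl]methanol
Product: 4 5-(tert-butyldimethylsilyl)-4-(hydroxymethyl)furan-3-carbaldehyde
Conditions: n-BuLi (2.2 equiv), DME, 0 °C; DMF, −78 °C to rt; H2O
Reagents that add atoms: N,N-dimethylformamide, CN(C)C=O
Why: With C2 blocked by silicon, the lithium alkoxide directs the second lithiation to the adjacent C4 (directed ortho-metalation), and formylation installs C8 on the future C7.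

Step 4
Reactants: 4 5-(tert-butyldimethylsilyl)-4-(hydroxymethyl)furan-3-carbaldehyde
Product: 5 5-(tert-butyldimethylsilyl)-4-{[(tert-butyldimethylsilyl)oxy]methyl}furan-3-carbaldehyde
Conditions: TBSCl, imidazole, CH2Cl2, 0 °C to rt
Reagents that add atoms: tert-butyldimethylsilyl chloride, CC(C)(C)[Si](C)(C)Cl
Why: Standard silylation protects the C13 hydroxyl as a poor leaving group for the later enolate chemistry.

Step 5
Reactants: 5 5-(tert-butyldimethylsilyl)-4-{[(tert-butyldimethylsilyl)oxy]methyl}furan-3-carbaldehyde; 6 ethyl 2-(bromomethyl)prop-2-enoate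
Product: 9 (5R)-5-FurSi-3-methylideneoxolan-2-one, via TMS ether 7 (not isolated), via hydroxy ester 8 (not isolated)
Conditions: CrCl2 (10 mol %), chiral tridentate carbazole bis(oxazoline) ligand (10 mol %, the enantiomer that delivers the 8R alcohol), Mn (2 equiv), TMSCl, i-Pr2NEt (cat.), THF, rt; then 1 M aq. HCl, THF, 0 °C to rt
Reagents that add atoms: none
Why: Chromium-catalysed enantioselective Nozaki–Hiyama–Kishi-type 2-(alkoxycarbonyl)allylation (asymmetric Barbier reaction) forms C8–C9, the ligand on chromium setting C8 (R), and the hydroxy ester lactonises on acidic work-up.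

Step 6
Reactants: 9 (5R)-5-FurSi-3-methylideneoxolan-2-one
Product: 10 (3R,5R)-5-FurSi-3-methyloxolan-2-one
Conditions: H2 (1 atm), RhCl(PPh3)3 (5 mol %), benzene–EtOH, rt
Reagents that add atoms: none
Why: Homogeneous hydrogenation of the exocyclic alkene from the face anti to the C8 furyl group should set C10 cis to it (3R) without touching the furan.

Step 7
Reactants: 10 (3R,5R)-5-FurSi-3-methyloxolan-2-one
Product: 11 (3R,5R)-5-FurSi-3-methyloxolan-2-ol (anomer mixture)
Conditions: i-Bu2AlH (1.1 equiv), CH2Cl2, −78 °C; aq. potassium sodium tartrate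
Reagents that add atoms: none
Why: Low-temperature partial reduction of a γ-lactone stops at the lactol.

Step 8
Reactants: 11 (3R,5R)-5-FurSi-3-methyloxolan-2-ol
Product: 12 (1R,3R)-1-FurSi-3-methylpent-4-yn-1-ol
Conditions: dimethyl (1-diazo-2-oxopropyl)phosphonate, K2CO3, MeOH, 0 °C to rt
Reagents that add atoms: dimethyl (1-diazo-2-oxopropyl)phosphonate, COP(=O)(OC)C(=[N+]=[N-])C(C)=O
Why: Ohira–Bestmann (Seyferth–Gilbert) homologation of the open hydroxy-aldehyde form gives the terminal alkyne C1≡C2 and frees the C8 hydroxyl; the mild carbonate base should leave the α-stereocentre C10 intact.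

Step 9
Reactants: 12 (1R,3R)-1-FurSi-3-methylpent-4-yn-1-ol
Product: 13 tert-butyl{[(1R,3R)-1-FurSi-3-methylpent-4-yn-1-yl]oxy}dimethylsilane
Conditions: TBSOTf, 2,6-lutidine, CH2Cl2, −78 to 0 °C
Reagents that add atoms: tert-butyldimethylsilyl triflate, CC(C)(C)[Si](C)(C)OS(=O)(=O)C(F)(F)F
Why: Silyl triflate silylation of the hindered secondary alcohol prevents later spiroketal formation from the C8 oxygen.

Step 10
Reactants: 14 [(2S)-2-methyloxiran-2-yl]methanol ((S)-2-methylglycidol)
Product: 15 (2R)-2-{[(4-methoxybenzyl)oxy]methyl}-2-methyloxirane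
Conditions: NaH, 4-methoxybenzyl chloride, n-Bu4NI (cat.), THF–DMF, 0 °C to rt
Reagents that add atoms: 4-methoxybenzyl chloride, COc1ccc(CCl)cc1
Why: Williamson etherification leaves the epoxide and the stereocentre (future C4) untouched; only the descriptor changes.

Step 11
Reactants: 13 tert-butyl{[(1R,3R)-1-FurSi-3-methylpent-4-yn-1-yl]oxy}dimethylsilane; 15 (2R)-2-{[(4-methoxybenzyl)oxy]methyl}-2-methyloxirane
Product: 16 (2R,6R,8R)-8-[(tert-butyldimethylsilyl)oxy]-8-FurSi-1-[(4-methoxybenzyl)oxy]-2,6-dimethyloct-4-yn-2-ol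
Conditions: n-BuLi (1.05 equiv), THF, −78 °C; BF3·OEt2; then 15, −78 °C
Reagents that add atoms: none
Why: Lewis acid-assisted SN2 opening of the epoxide by the lithium acetylide at its unsubstituted CH2 forms C2–C3 and leaves the C4 tertiary alcohol with its configuration unchanged.

Step 12
Reactants: 16 (2R,6R,8R)-8-[(tert-butyldimethylsilyl)oxy]-8-FurSi-1-[(4-methoxybenzyl)oxy]-2,6-dimethyloct-4-yn-2-ol
Product: 18 4-[(1R,3R,7R)-1-[(tert-butyldimethylsilyl)oxy]-7-hydroxy-8-[(4-methoxybenzyl)oxy]-3,7-dimethyloct-4-yn-1-yl]-3-{[(tert-butyldimethylsilyl)oxy]methyl}furan-2(5H)-one, via furan-2(3H)-one 17 (not isolated)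
Conditions: AcOOH (in AcOH), NaOAc, CH2Cl2, 0 °C to rt; then Et3N (cat.), rt
Reagents that add atoms: peracetic acid, CC(=O)OO
Why: Peracid oxidation of a 2-silylfuran (ipso attack at the C–Si carbon with loss of silicon) gives the β,γ-unsaturated lactone, which conjugates to the 3,4-disubstituted butenolide with the carbonyl at the former C–Si carbon (C12).

Step 13
Reactants: 18 the butenolide alkynol from step 12
Product: 20 4-{(1R,3R)-1-[(tert-butyldimethylsilyl)oxy]-3-[(2S,5R)-2-methoxy-5-{[(4-methoxybenzyl)oxy]methyl}-5-methyloxolan-2-yl]butyl}-3-{[(tert-butyldimethylsilyl)oxy]methyl}furan-2(5H)-one, via dihydrofuran enol ether 19 (not isolated)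
Conditions: Ph3PAuCl (2 mol %), AgBF4 (2 mol %), PPTS (5 mol %), MeOH–CH2Cl2, rt
Reagents that add atoms: methanol, CO
Why: Gold-catalysed 5-endo-dig hydroalkoxylation by the C4 hydroxyl and acid-catalysed addition of methanol to the enol ether give the oxolane methyl ketal; C1 forms under equilibrating conditions as both anomers, so the anomer with OMe cis to the C4 methyl is collected and the remainder re-equilibrated under the same conditions.

Step 14
Reactants: 20 the methyl ketal PMB ether from step 13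
Product: 21 primary alcohol (20 with the PMB ether at C5 replaced by OH)
Conditions: DDQ, CH2Cl2–pH 7 phosphate buffer, 0 °C
Reagents that add atoms: none
Why: Oxidative cleavage of the PMB ether under buffered conditions spares the ketal, the silyl ethers and the electron-poor butenolide.

Step 15
Reactants: 21 the C5 primary alcohol
Product: 22 aldehyde ((2R,5S)-5-methoxy-2-methyloxolane-2-carbaldehyde carrying the 8R,10R side chain and butenolide of 20)
Conditions: Dess–Martin periodinane, NaHCO3, CH2Cl2, 0 °C to rt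
Reagents that add atoms: none
Why: Dess–Martin oxidation gives an aldehyde on a quaternary carbon, which cannot enolise or epimerise.

Step 16
Reactants: 22 the C5 aldehyde
Product: 25 (1S,4R,8R,10R)-8,13-bis[(tert-butyldimethylsilyl)oxy]-1,4-epoxy-1-methoxygermacra-5E,7(11)-dien-6,12-olide, via lithium aldolate 23 (not isolated), via aldol acetate 24 (not isolated)
Conditions: LiN(SiMe3)2 (1.3 equiv), THF (2 mM), −78 °C; Ac2O, −78 to 0 °C; DBU, 0 °C to rt
Reagents that add atoms: none
Why: LiN(SiMe3)2 removes a C6 proton of the butenolide to give the aromatic lithium 2-furanolate, whose γ-carbon C6 adds to the non-enolisable aldehyde C5; the aldolate is acetylated, and DBU then removes the remaining C6–H and expels acetate (E1cB) to leave the C5=C6 double bond. The closest known reaction type is the vinylogous aldol condensation of 2(5H)-furanones with aldehydes followed by acylation and base elimination to γ-alkylidene butenolides, used here in a ring-closing sense. The nine-membered ring (C4–C5–C6–C7–C8–C9–C10–C1–O) closes by intramolecular carbonyl addition in the exo mode (9-exo-trig), the two reacting arms being held cis on the oxolane ring. No stereocentre of the product is created: the transient centres at C5 and C6 are erased in the elimination, so every aldol diastereomer converges on one alkene, and only the 5E geometry (C4 cis to C7) fits the ring. The step needs ring closure over oligomerisation (high dilution and the cis-2,5 template), γ- over α-attack (C11 is fully substituted and its adduct reverts), and no attack on C1 (the methyl ketal blocks the otherwise easy six-membered aldol onto a C1 ketone); the silyl ethers at C8 and C13 are too poor as leaving groups to compete with acetate.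

Step 17
Reactants: 25 the bis-silyl bridged dienolide
Product: 26 (1S,4R,8R,10R)-1,4-epoxy-8,13-dihydroxy-1-methoxygermacra-5E,7(11)-dien-6,12-olide
Conditions: HF·pyridine, pyridine, THF, 0 °C to rt
Reagents that add atoms: none
Why: Buffered fluoride cleaves both silyl ethers and should spare the methyl ketal and the dienyl lactone.

Step 18
Reactants: 26 the 8,13-diol
Product: 27 (1S,4R,8R,10R)-13-acetoxy-1,4-epoxy-8-hydroxy-1-methoxygermacra-5E,7(11)-dien-6,12-olide
Conditions: Ac2O (1.1 equiv), 2,4,6-collidine, CH2Cl2, −20 °C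
Reagents that add atoms: acetic anhydride, CC(=O)OC(C)=O
Why: Acetylation should select the unhindered primary allylic C13 hydroxyl over the secondary C8 hydroxyl flanked by the tetrasubstituted alkene.

Step 19
Reactants: 28 methyl (2S)-2-methyloxirane-2-carboxylate
Product: 29 potassium (2S)-2-methyloxirane-2-carboxylate
Conditions: KOH (1.0 equiv), MeOH–H2O, 0 °C; evaporation
Reagents that add atoms: potassium hydroxide, [K+].[OH-]
Why: Cold stoichiometric saponification gives the stable carboxylate salt without opening the epoxide or touching the quaternary stereocentre.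

Step 20
Reactants: 27 the 13-acetate 8-alcohol; 29 potassium (2S)-2-methyloxirane-2-carboxylate
Product: 31 (1S,4R,8R,10R)-13-acetoxy-1,4-epoxy-1-methoxy-8-{[(2S)-2-methyloxirane-2-carbonyl]oxy}germacra-5E,7(11)-dien-6,12-olide, via mixed anhydride 30 (not isolated)
Conditions: 2,4,6-trichlorobenzoyl chloride, THF, rt; then 27, DMAP, toluene, rt
Reagents that add atoms: none
Why: Yamaguchi esterification through the mixed anhydride and the acylpyridinium acylates the hindered C8 alcohol without acid, so the epoxide and both stereocentres are kept.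

Step 21
Reactants: 31 the epoxy ester
Product: 32 (1S,4R,8R,10R)-13-acetoxy-8-{[(2R)-3-chloro-2-hydroxy-2-methylpropanoyl]oxy}-1,4-epoxy-1-hydroxygermacra-5E,7(11)-dien-6,12-olide (the target)
Conditions: 2 M aq. HCl, LiCl (excess), THF, 0 °C to rt
Reagents that add atoms: hydrogen chloride, Cl; water, O
Why: Acid-promoted SN2 opening of the glycidic ester by chloride at the unsubstituted CH2 leaves the C2′–O bond intact (2′R), and the same acid hydrolyses the methyl ketal to the bridged hemiketal, whose C1 configuration (S) is fixed by the C4 bridgehead.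

## Compound list

1 | furan-3-ylmethanol | OCc1ccoc1 | starting material
2 | tert-butyl(furan-3-ylmethoxy)dimethylsilane | CC(C)(C)[Si](C)(C)OCc1ccoc1 | intermediate
3 | [2-(tert-butyldimethylsilyl)furan-3-yl]methanol | OCc1ccoc1[Si](C)(C)C(C)(C)C | intermediate
4 | 5-(tert-butyldimethylsilyl)-4-(hydroxymethyl)furan-3-carbaldehyde | OCc1c(C=O)coc1[Si](C)(C)C(C)(C)C | intermediate
5 | 5-(tert-butyldimethylsilyl)-4-{[(tert-butyldimethylsilyl)oxy]methyl}furan-3-carbaldehyde | CC(C)(C)[Si](C)(C)OCc1c(C=O)coc1[Si](C)(C)C(C)(C)C | intermediate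
6 | ethyl 2-(bromomethyl)prop-2-enoate | CCOC(=O)C(=C)CBr | starting material
7 | ethyl (4R)-4-FurSi-2-methylidene-4-[(trimethylsilyl)oxy]butanoate | CCOC(=O)C(=C)C[C@@H](O[Si](C)(C)C)c1coc([Si](C)(C)C(C)(C)C)c1CO[Si](C)(C)C(C)(C)C | intermediate (not isolated)
8 | ethyl (4R)-4-FurSi-4-hydroxy-2-methylidenebutanoate | CCOC(=O)C(=C)C[C@@H](O)c1coc([Si](C)(C)C(C)(C)C)c1CO[Si](C)(C)C(C)(C)C | intermediate (not isolated)
9 | (5R)-5-FurSi-3-methylideneoxolan-2-one | C=C1C[C@@H](OC1=O)c1coc([Si](C)(C)C(C)(C)C)c1CO[Si](C)(C)C(C)(C)C | intermediate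
10 | (3R,5R)-5-FurSi-3-methyloxolan-2-one (cis) | C[C@@H]1C[C@@H](OC1=O)c1coc([Si](C)(C)C(C)(C)C)c1CO[Si](C)(C)C(C)(C)C | intermediate
11 | (3R,5R)-5-FurSi-3-methyloxolan-2-ol (anomer mixture) | C[C@@H]1C[C@@H](OC1O)c1coc([Si](C)(C)C(C)(C)C)c1CO[Si](C)(C)C(C)(C)C | intermediate
12 | (1R,3R)-1-FurSi-3-methylpent-4-yn-1-ol | C#C[C@H](C)C[C@@H](O)c1coc([Si](C)(C)C(C)(C)C)c1CO[Si](C)(C)C(C)(C)C | intermediate
13 | tert-butyl{[(1R,3R)-1-FurSi-3-methylpent-4-yn-1-yl]oxy}dimethylsilane | C#C[C@H](C)C[C@@H](O[Si](C)(C)C(C)(C)C)c1coc([Si](C)(C)C(C)(C)C)c1CO[Si](C)(C)C(C)(C)C | intermediate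
14 | [(2S)-2-methyloxiran-2-yl]methanol | OC[C@@]1(C)CO1 | starting material
15 | (2R)-2-{[(4-methoxybenzyl)oxy]methyl}-2-methyloxirane | COc1ccc(COC[C@@]2(C)CO2)cc1 | intermediate
16 | (2R,6R,8R)-8-[(tert-butyldimethylsilyl)oxy]-8-FurSi-1-[(4-methoxybenzyl)oxy]-2,6-dimethyloct-4-yn-2-ol | COc1ccc(COC[C@](C)(O)CC#C[C@H](C)C[C@@H](O[Si](C)(C)C(C)(C)C)c2coc([Si](C)(C)C(C)(C)C)c2CO[Si](C)(C)C(C)(C)C)cc1 | intermediate
17 | furan-2(3H)-one isomer of 18 (C6=C7 double bond, C11–H) | COc1ccc(COC[C@](C)(O)CC#C[C@H](C)C[C@@H](O[Si](C)(C)C(C)(C)C)C2=COC(=O)C2CO[Si](C)(C)C(C)(C)C)cc1 | intermediate (not isolated)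
18 | 4-[(1R,3R,7R)-1-[(tert-butyldimethylsilyl)oxy]-7-hydroxy-8-[(4-methoxybenzyl)oxy]-3,7-dimethyloct-4-yn-1-yl]-3-{[(tert-butyldimethylsilyl)oxy]methyl}furan-2(5H)-one | COc1ccc(COC[C@](C)(O)CC#C[C@H](C)C[C@@H](O[Si](C)(C)C(C)(C)C)C2=C(CO[Si](C)(C)C(C)(C)C)C(=O)OC2)cc1 | intermediate
19 | 2,3-dihydrofuran enol ether (C1=C2) formed from 18 by cycloisomerisation; C4 R, C8 R, C10 R | CC(C)(C)[Si](C)(C)OCC1=C(COC1=O)[C@H](O[Si](C)(C)C(C)(C)C)C[C@@H](C)C2=CC[C@](C)(COCc3ccc(OC)cc3)O2 | intermediate (not isolated)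
20 | 4-{(1R,3R)-1-[(tert-butyldimethylsilyl)oxy]-3-[(2S,5R)-2-methoxy-5-{[(4-methoxybenzyl)oxy]methyl}-5-methyloxolan-2-yl]butyl}-3-{[(tert-butyldimethylsilyl)oxy]methyl}furan-2(5H)-one (OMe cis to the C4 methyl) | CC(C)(C)[Si](C)(C)OCC1=C(COC1=O)[C@H](O[Si](C)(C)C(C)(C)C)C[C@@H](C)[C@]2(OC)CC[C@](C)(COCc3ccc(OC)cc3)O2 | intermediate
21 | C5 primary alcohol corresponding to 20 (same configuration) | CC(C)(C)[Si](C)(C)OCC1=C(COC1=O)[C@H](O[Si](C)(C)C(C)(C)C)C[C@@H](C)[C@]2(OC)CC[C@](C)(CO)O2 | intermediate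
22 | C5 aldehyde corresponding to 21: (2R,5S)-5-methoxy-2-methyloxolane-2-carbaldehyde with the 8R,10R side chain and butenolide | CC(C)(C)[Si](C)(C)OCC1=C(COC1=O)[C@H](O[Si](C)(C)C(C)(C)C)C[C@@H](C)[C@]2(OC)CC[C@](C)(C=O)O2 | intermediate
23 | lithium aldolate (C5–O⁻, C6–H; mixture at C5 and C6) of the ring-closed lactone | CC(C)(C)[Si](C)(C)OCC1=C2C(OC1=O)C([O-])[C@@]3(C)CC[C@](OC)(O3)[C@H](C)C[C@H]2O[Si](C)(C)C(C)(C)C.[Li+] | intermediate (not isolated)
24 | aldol acetate (C5–OAc, C6–H; mixture at C5 and C6) | CC(C)(C)[Si](C)(C)OCC1=C2C(OC1=O)C(OC(C)=O)[C@@]3(C)CC[C@](OC)(O3)[C@H](C)C[C@H]2O[Si](C)(C)C(C)(C)C | intermediate (not isolated)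
25 | (1S,4R,8R,10R)-8,13-bis[(tert-butyldimethylsilyl)oxy]-1,4-epoxy-1-methoxygermacra-5E,7(11)-dien-6,12-olide | CC(C)(C)[Si](C)(C)OCC1=C2/C(=C\[C@@]3(C)CC[C@](OC)(O3)[C@H](C)C[C@H]2O[Si](C)(C)C(C)(C)C)OC1=O | intermediate
26 | (1S,4R,8R,10R)-1,4-epoxy-8,13-dihydroxy-1-methoxygermacra-5E,7(11)-dien-6,12-olide | OCC1=C2/C(=C\[C@@]3(C)CC[C@](OC)(O3)[C@H](C)C[C@H]2O)OC1=O | intermediate
27 | (1S,4R,8R,10R)-13-acetoxy-1,4-epoxy-8-hydroxy-1-methoxygermacra-5E,7(11)-dien-6,12-olide | CC(=O)OCC1=C2/C(=C\[C@@]3(C)CC[C@](OC)(O3)[C@H](C)C[C@H]2O)OC1=O | intermediate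
28 | methyl (2S)-2-methyloxirane-2-carboxylate | COC(=O)[C@]1(C)CO1 | starting material
29 | potassium (2S)-2-methyloxirane-2-carboxylate | [K+].[O-]C(=O)[C@]1(C)CO1 | intermediate
30 | (2S)-2-methyloxirane-2-carboxylic 2,4,6-trichlorobenzoic anhydride | O=C(OC(=O)c1c(Cl)cc(Cl)cc1Cl)[C@]2(C)CO2 | intermediate (not isolated)
31 | (1S,4R,8R,10R)-13-acetoxy-1,4-epoxy-1-methoxy-8-{[(2S)-2-methyloxirane-2-carbonyl]oxy}germacra-5E,7(11)-dien-6,12-olide | CC(=O)OCC1=C2/C(=C\[C@@]3(C)CC[C@](OC)(O3)[C@H](C)C[C@H]2OC(=O)[C@]4(C)CO4)OC1=O | intermediate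
32 | (1S,4R,8R,10R)-13-acetoxy-8-{[(2R)-3-chloro-2-hydroxy-2-methylpropanoyl]oxy}-1,4-epoxy-1-hydroxygermacra-5E,7(11)-dien-6,12-olide | CC(=O)OCC1=C2/C(=C\[C@@]3(C)CC[C@](O)(O3)[C@H](C)C[C@H]2OC(=O)[C@@](C)(O)CCl)OC1=O | target

## Step count and risks

Total step count: 21. Longest linear sequence: 19 steps (steps 1–9, 11–18, 20, 21).

**Step 16 (ring closure).** Intermolecular aldol oligomerisation or retro-aldol reversal before acetylation may outrun the nine-membered ring closure. The fallback closes the same C5–C6 bond at the furan stage by an intramolecular Nozaki–Hiyama–Kishi reaction, a closure type known for oxa-bridged nine-membered rings, and unmasks the butenolide afterwards. Setting out from 16, lithiation of the free furan α-position C6 (n-BuLi, 2.2 equiv, THF, −78 to 0 °C) and iodine quench would give the iodofuran F1. Gold-catalysed methanol ketalisation as in step 13 would give the iodofuran methyl ketal F2 (the iodine also blocks the nucleophilic furan carbon), DDQ the primary alcohol F3, and Dess–Martin oxidation the aldehyde F4. CrCl2 with NiCl2 (cat.) in DMSO–THF at high dilution should then join C6 to C5 and give the furan-fused nine-membered carbinol F5, which is acetylated (Ac2O, DMAP) to the acetate F6. Peracetic acid oxidation of the 2-silylfuran as in step 12 then gives aldol acetate 24, and DBU elimination rejoins the route at 25.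

**Step 21 (epoxide opening and ketal hydrolysis in one pot).** Water may open the epoxide to the diol, or the acid may cause acyl loss or migration before chloride is delivered. The fallback forms the chlorohydrin before the esterification. Setting out from 29, concentrated aqueous HCl at 0 °C would give (2R)-3-chloro-2-hydroxy-2-methylpropanoic acid F7. Bis-silylation (Et3SiCl, imidazole) gives triethylsilyl (2R)-3-chloro-2-methyl-2-[(triethylsilyl)oxy]propanoate F8, and oxalyl chloride with catalytic DMF converts the silyl ester into (2S)-3-chloro-2-methyl-2-[(triethylsilyl)oxy]propanoyl chloride F9. Acylation of 27 with F9 (pyridine, DMAP, CH2Cl2) gives the silyl-protected ester F10. Dilute aqueous HCl in THF then removes the triethylsilyl group and hydrolyses the ketal, coming back to the route at 32.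

**Step 12 (furan to butenolide).** Peracid may oxidise elsewhere in the molecule, or the C13 silyloxy group may be lost by β-elimination during the base-induced shift of the double bond into conjugation. The fallback uses photo-oxygenation instead. Setting out from 16, singlet oxygen (O2, hν, tetraphenylporphyrin, CH2Cl2, −78 °C) should convert the 2-silylfuran regiospecifically into the γ-hydroxybutenolide F11, with the carbonyl at the former C–Si carbon. NaBH4 reduction of its ring-opened aldehyde form (MeOH, 0 °C) and acidic work-up relactonise to the butenolide, coming back to the route at 18 without passing through the deconjugated lactone.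

## Further compounds

F1 | step 16 | (2R,6R,8R)-8-[(tert-butyldimethylsilyl)oxy]-8-[5-(tert-butyldimethylsilyl)-4-{[(tert-butyldimethylsilyl)oxy]methyl}-2-iodofuran-3-yl]-1-[(4-methoxybenzyl)oxy]-2,6-dimethyloct-4-yn-2-ol | COc1ccc(COC[C@](C)(O)CC#C[C@H](C)C[C@@H](O[Si](C)(C)C(C)(C)C)c2c(I)oc([Si](C)(C)C(C)(C)C)c2CO[Si](C)(C)C(C)(C)C)cc1
F2 | step 16 | iodofuran methyl ketal: the (2S,5R)-2-methoxy-5-(PMB-oxymethyl)-5-methyloxolane of 20 carrying the 5-TBS-4-(TBS-oxymethyl)-2-iodofuran-3-yl group in place of the butenolide | CC(C)(C)[Si](C)(C)OCc1c([Si](C)(C)C(C)(C)C)oc(I)c1[C@H](O[Si](C)(C)C(C)(C)C)C[C@@H](C)[C@]2(OC)CC[C@](C)(COCc3ccc(OC)cc3)O2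
F3 | step 16 | C5 primary alcohol corresponding to F2 | CC(C)(C)[Si](C)(C)OCc1c([Si](C)(C)C(C)(C)C)oc(I)c1[C@H](O[Si](C)(C)C(C)(C)C)C[C@@H](C)[C@]2(OC)CC[C@](C)(CO)O2
F4 | step 16 | C5 aldehyde corresponding to F3 | CC(C)(C)[Si](C)(C)OCc1c([Si](C)(C)C(C)(C)C)oc(I)c1[C@H](O[Si](C)(C)C(C)(C)C)C[C@@H](C)[C@]2(OC)CC[C@](C)(C=O)O2
F5 | step 16 | furan-fused nine-membered carbinol (C5–OH bonded to furan C6; 1S,4R,8R,10R; mixture at C5) | CC(C)(C)[Si](C)(C)OCc1c([Si](C)(C)C(C)(C)C)oc2c1[C@H](O[Si](C)(C)C(C)(C)C)C[C@@H](C)[C@]3(OC)CC[C@@](C)(O3)C2O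
F6 | step 16 | C5 acetate of F5 | CC(C)(C)[Si](C)(C)OCc1c([Si](C)(C)C(C)(C)C)oc2c1[C@H](O[Si](C)(C)C(C)(C)C)C[C@@H](C)[C@]3(OC)CC[C@@](C)(O3)C2OC(C)=O
F7 | step 21 | (2R)-3-chloro-2-hydroxy-2-methylpropanoic acid | C[C@](O)(CCl)C(=O)O
F8 | step 21 | triethylsilyl (2R)-3-chloro-2-methyl-2-[(triethylsilyl)oxy]propanoate | C[C@](O[Si](CC)(CC)CC)(CCl)C(=O)O[Si](CC)(CC)CC
F9 | step 21 | (2S)-3-chloro-2-methyl-2-[(triethylsilyl)oxy]propanoyl chloride | C[C@](O[Si](CC)(CC)CC)(CCl)C(Cl)=O
F10 | step 21 | (1S,4R,8R,10R)-13-acetoxy-8-{[(2R)-3-chloro-2-methyl-2-[(triethylsilyl)oxy]propanoyl]oxy}-1,4-epoxy-1-methoxygermacra-5E,7(11)-dien-6,12-olide | CC(=O)OCC1=C2/C(=C\[C@@]3(C)CC[C@](OC)(O3)[C@H](C)C[C@H]2OC(=O)[C@@](C)(O[Si](CC)(CC)CC)CCl)OC1=O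
F11 | step 12 | 5-hydroxy analogue of 18 (γ-hydroxybutenolide; mixture at the lactol carbon) | COc1ccc(COC[C@](C)(O)CC#C[C@H](C)C[C@@H](O[Si](C)(C)C(C)(C)C)C2=C(CO[Si](C)(C)C(C)(C)C)C(=O)OC2O)cc1
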